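In a one-step world a product climbs toward its balance on a single time constant, and I started from there, although in these flasks the coupling partner has two takers.

    starting material + coupling partner ⇌ target (K1 = 83 M⁻¹, k1 = 3.09 M⁻¹ s⁻¹)
    second substrate + coupling partner ⇌ second product (K2 = 45.9 M⁻¹, k2 = 9.31 M⁻¹ s⁻¹)
    target ⇌ isomer of the product (K3 = 5.66, k3 = 0.0849 s⁻¹)
    2 second substrate → homo dimer (k4 = 3.16 M⁻¹ s⁻¹)

| flask | starting material | coupling partner | second substrate | time | remark |
|---|---|---|---|---|---|
| Tuesday's | 0.010 M | 0.700 equiv | 1.00 equiv (fed, over 5.0 s) | 12 s | all else is in the flask from the start; the feed brings no volume worth counting |
| Saturday's | 0.010 M | 0.700 equiv | 1.00 equiv | 12 s | everything together at the start |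
| Friday's | 0.010 M | 0.700 equiv (fed, over 5.0 s) | 1.00 equiv | 12 s | all else is in the flask from the start; the feed brings no volume worth counting |
| Thursday's | 0.010 M | 0.700 equiv (fed, over 0.50 s) | 1.00 equiv | 12 s | all else is in the flask from the start; the feed brings no volume worth counting |
| Sunday's | 0.010 M | 0.700 equiv (in portions, 5, over 5.0 s) | 1.00 equiv | 12 s | first portion at the start, last at 5.0 s |

- a doubled species enters its step squared and goes two at a time
- run time (Tuesday's): 12 s

* the flask with the highest amount of target, in percent of the starting material charged ("all alike" if they lie within 1.5 percentage points) (Tuesday's / Saturday's / Friday's / Thursday's / Sunday's / all alike)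
* final target, as a percentage of the starting material charged, in Tuesday's
* final target, as a percentage of the starting material charged, in Saturday's
* final target, as a percentage of the starting material charged, in Friday's
* final target, as a percentage of the starting material charged, in Thursday's
* final target, as a percentage of the starting material charged, in Sunday's

I treated target as a tank with a leak. Starting material and coupling partner fill it, a pseudo-first-order inflow while the partner level holds, and it drains back and on to its isomer at 0.122 s⁻¹; I left out the return from the isomer. Over 12 s such a tank has a memory window of 6.30 s, so its level is the inflow rate times that window.

In my first extreme, second substrate never touched the partner, and all 0.00700 M stayed free. In my second, second substrate stayed as charged and held partner as second product in balance. That binding relaxes with a half-life of 1.92 s, shorter than the 32 s forward half-life of starting material by the coupling alone in Saturday's, so I took it as settled and reckoned with the free share of the partner, one over one plus the equilibrium constant of the binding times second substrate: 68.5 %.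

I put starting material, lost at that pace, on average at 91.1 % of its charge. With that cut on both, the first extreme gave 12.4 % and the second 8.51 %. Homo dimer takes second substrate with a first half-life, by that step alone, of 15.8 s, longer than the run, so I expected second substrate to sag without vanishing and placed the real flask near the low end. Partner fed over 5.0 s arrives on average 2.50 s late, which shrinks the window to 5.62 s and gives 7.59 %. For Tuesday's, with second substrate fed over 5.0 s, I used 68.5 % for the last 4.71 s of the window and, for the remaining 1.59 s, during the feed, the mean of a full share and 68.5 %; that gave 9.00 %. The gap from there down to 7.59 % is 1.4 percentage points, smaller than the margin of 1.5 points, so I expected the flasks to count as equal.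

The forecast said all alike, with Tuesday's 9.1 %, Saturday's 8.9 %, Friday's 8.2 %, Thursday's 8.9 % and Sunday's 8.3 %, on the ground that “the final amount depends mostly on the partner level over the last several seconds”.

The flasks came out all alike: Tuesday's 8.96 %, Saturday's 8.76 %, Thursday's 8.73 %, Friday's 8.31 % and Sunday's 8.27 %, a spread of 0.69 points. Saturday's lay between 8.51 % and 12.4 %, and Friday's stood above my 7.59 %. For a neighbour of Sunday's, charged with 0.0025 M of starting material at the same equivalents, I reckoned a free share of 89.7 %, and the same window of 5.62 s gave me 2.65 %. That neighbour held 2.71 % of target at 12.0 s.

The constants used here are made up; no experiment stands behind them.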